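Two numbers are asked of this flask; their ratio is what to watch when the run is repeated, and the level of the complex with one exchanged has to be read as well.

1. the complex with two exchanged standing at 8.0 d, as a percentage of the starting complex charged
2. the complex with one exchanged standing at 8.0 d, as a percentage of the starting complex charged

| flask | starting complex | incoming ligand | remark | time |
|---|---|---|---|---|
| autumn | 0.025 M | 1.2 equiv | run made earlier |  |
| dusk | 0.10 M | 1.2 equiv | run made earlier |  |
| noon | 0.050 M | 0.60 equiv | run made earlier |  |
| flask | 0.050 M | 1.20 equiv |  | 8.0 d |

| run | time / d | complex with two exchanged / % | complex with one exchanged / % |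
|---|---|---|---|
| autumn | 1.25 | 23.9 | 28.2 |
| autumn | 2.50 | 23.2 | 27.9 |
| autumn | 4.00 | 23.8 | 27.6 |
| autumn | 5.00 | 23.6 | 27.8 |
| autumn | 6.00 | 23.1 | 27.9 |
| autumn | 8.00 | 23.3 | 28.2 |
| dusk | 1.25 | 23.2 | 28.3 |
| dusk | 2.50 | 23.2 | 28.0 |
| dusk | 4.00 | 22.8 | 28.1 |
| dusk | 5.00 | 22.6 | 28.2 |
| dusk | 6.00 | 23.0 | 27.5 |
| dusk | 8.00 | 22.9 | 28.7 |
| noon | 0.625 | 7.4 | 31.6 |
| noon | 1.25 | 8.2 | 31.9 |
| noon | 2.50 | 7.9 | 32.1 |
| noon | 4.00 | 8.0 | 32.3 |
| noon | 8.00 | 7.1 | 31.9 |

(each reading ± 0.3 percentage points)

- the numbers in the tables scatter with a standard deviation of 0.3 percentage points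

Pooled over the autumn and dusk runs, the readings give 0.828. This is the split, c(complex with two exchanged) over c(complex with one exchanged) on the plateau, a ratio of standing amounts. The noon run, at 0.60 equiv, reads 0.242. Between these charges, then, the split grows as the equivalents raised to the power 1.78.

Two chemists read these runs differently. The first says the plateau is frozen: concentration went from 0.025 M to 0.10 M with the split hardly moving, so the mean of each column serves. The second says the flask still creeps, since the complex with two exchanged falls from 23.9 % to 23.3 % in the autumn run, so the last readings of autumn and dusk should be trusted: 23.1 % and 28.4 %. I side with the first, because that fall of 0.6 points is a difference of two readings, each with scatter 0.3 points. My reckoning is 28.0 % of the complex with one exchanged, and the split then gives 23.2 % of the complex with two exchanged.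

The forecast, on the first chemist's side, says 23.2 % (22.7 % to 23.7 %) and 28 % (27.6 % to 28.4 %), holding that “each run has reached its plateau”.

The flask gives 23.3 % and 28.0 %, a split of 0.832, about the 0.828 read from the runs.

    starting complex + incoming ligand → leaving ligand + complex with one exchanged (k = 82.0 M⁻¹ h⁻¹)
    complex with one exchanged + incoming ligand → leaving ligand + complex with two exchanged (k = 37.0 M⁻¹ h⁻¹)
    complex with two exchanged + incoming ligand → leaving ligand + complex with three exchanged (k = 7.20 M⁻¹ h⁻¹)
    complex with two exchanged ⇌ isomer of the product (K = 0.720, k = 0.350 h⁻¹)
    2 starting complex → self-condensation product (k = 24.0 M⁻¹ h⁻¹)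

The second chemist's moving flask is the true picture before 0.0639 d, when nineteen twentieths of the conversion at the asked time is reached, and over the second half of the time the largest change of any share is 0.18 points, less than the scatter. Carried to a neighbour flask charged with 0.480 equiv, the power law predicts a split of 0.162. That neighbour stood at 5.27 % and 29.1 %, a split of 0.181.

The runs were generated by integration with made-up constants.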